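The quinone ring B (C1–C4, C4a, C8a; side chain on C2) is cut into an aroyl sulfoxonium ylide, which supplies ring A with C4 and C3, and a terminal alkyne, which supplies C1 and C2 with the complete (S)-side chain. A Cp*Rh-catalysed C–H activation/annulation joins them in one operation. The C4 acyl unit directs metalation of the neighbouring C8a–H, alkyne insertion forms C1–C8a, and alkenyl-to-carbene migration with loss of DMSO forms C2–C3. The feature exploited is that C3 is an unsubstituted CH and C2 carries the only substituent, so C1–C2 maps onto a terminal alkyne. Oxidation at C1 and unmasking of ring A follow.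

Key step: step 7

Remark: atom numbers are those of the naphthalene-1,4-dione target; naphthazarin tautomers interconvert rapidly, so either ring may end as the quinone. Compounds 1, 3, 8, 9 and 14 are taken as commercially available.

Step 1
Reactants: 1 4-methylpent-3-enoic acid
Product: 2 N-methoxy-N,4-dimethylpent-3-enamide
Conditions: CDI, CH2Cl2, rt; then MeNH(OMe)·HCl, rt
Reagents that add atoms: N,O-dimethylhydroxylamine hydrochloride, CNOC.Cl
Why: Weinreb amide formation through the acyl imidazolide needs no strong base, so the β,γ-double bond should not migrate.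

Step 2
Reactants: 2 N-methoxy-N,4-dimethylpent-3-enamide; 3 ethynyltrimethylsilane
Product: 4 6-methyl-1-(trimethylsilyl)hept-5-en-1-yn-3-one
Conditions: 3, n-BuLi, THF, −78 °C; then 2, −78 to −20 °C; quench into cold 1 M HCl
Reagents that add atoms: none
Why: Weinreb ketone synthesis, in which the chelated tetrahedral intermediate prevents over-addition and the acidic quench keeps the liberated amine from adding to the ynone.

Step 3
Reactants: 4 6-methyl-1-(trimethylsilyl)hept-5-en-1-yn-3-one
Product: 5 (3S)-6-methyl-1-(trimethylsilyl)hept-5-en-1-yn-3-ol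
Conditions: Ru(p-cymene)[(S,S)-TsDPEN] (2 mol%), i-PrOH, rt
Reagents that add atoms: none
Why: Noyori asymmetric transfer hydrogenation of an alkynyl ketone, in which the (S,S)-catalyst distinguishes the alkynyl from the alkyl substituent and should deliver hydride to the face that gives the (S)-carbinol, under base-free conditions that spare the skipped enone.

Step 4
Reactants: 5 (3S)-6-methyl-1-(trimethylsilyl)hept-5-en-1-yn-3-ol
Product: 6 (3S)-3-[(tert-butyldimethylsilyl)oxy]-6-methyl-1-(trimethylsilyl)hept-5-en-1-yne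
Conditions: TBSCl, imidazole, DMF, rt
Reagents that add atoms: tert-butyldimethylsilyl chloride, CC(C)(C)[Si](C)(C)Cl
Why: Standard O-silylation; the silyl ether is chosen because it is a poor leaving group in the later rhodium chemistry.

Step 5
Reactants: 6 (3S)-3-[(tert-butyldimethylsilyl)oxy]-6-methyl-1-(trimethylsilyl)hept-5-en-1-yne
Product: 7 (3S)-3-[(tert-butyldimethylsilyl)oxy]-6-methylhept-5-en-1-yne
Conditions: K2CO3 (cat.), MeOH, rt
Reagents that add atoms: none
Why: Methanolysis cleaves the alkynyl C–Si bond selectively while the O–TBS ether and the stereocentre are untouched.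

Step 6
Reactants: 8 2,5-dimethoxybenzoyl chloride; 9 trimethylsulfoxonium iodide
Product: 10 1-(2,5-dimethoxyphenyl)-2-[dimethyl(oxo)-λ6-sulfanylidene]ethan-1-one
Conditions: 9 (3 equiv), KOtBu (3 equiv), THF, reflux; then 0 °C, add 8, rt
Reagents that add atoms: none
Why: Corey–Chaykovsky-type C-acylation of dimethylsulfoxonium methylide, in which a second equivalent of ylide deprotonates the acylsulfoxonium salt to the stabilised β-keto ylide.

Step 7
Reactants: 10 1-(2,5-dimethoxyphenyl)-2-[dimethyl(oxo)-λ6-sulfanylidene]ethan-1-one (1.5 equiv); 7 (3S)-3-[(tert-butyldimethylsilyl)oxy]-6-methylhept-5-en-1-yne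
Product: 11 3-[(1S)-1-[(tert-butyldimethylsilyl)oxy]-4-methylpent-3-en-1-yl]-5,8-dimethoxynaphthalen-1-ol
Conditions: [Cp*RhCl2]2 (4 mol%), AgSbF6 (16 mol%), NaOAc (50 mol%), ClCH2CH2Cl, 80 °C, N2
Reagents that add atoms: none
Why: Acetate-assisted metalation of 10 by cationic Cp*Rh (trivalent rhodium) at the only free position ortho to the acyl group gives a five-membered rhodacycle; alkyne 7 inserts into the Rh–aryl bond with the aryl carbon going to the unsubstituted alkyne carbon (C1–C8a), loss of DMSO from the bound ylide gives a rhodium carbene into which the alkenyl group migrates (C2–C3), and protonation of the rhodium naphtholate releases 11. The closest known reaction type is the Cp*Rh-catalysed C–H activation/annulation of aroyl sulfoxonium ylides with alkynes to 1-naphthols, a redox-neutral formal [4+2] benzannulation. Ring B closes at C2–C3 by 1,1-migratory insertion inside a seven-membered rhodacycle, which amounts to a 6-endo closure onto the former ylide carbon. No stereocentre is formed and the propargylic centre takes part in no bond change; the poor leaving ability of the OTBS group should suppress β-oxygen elimination to an allene. Site selectivity is secured by the OMe group that blocks the second ortho position. The required insertion regiochemistry (substituted carbon on rhodium, CH on the arene) is the one generally found for terminal alkynes in such annulations and is reinforced by the bulky OTBS-bearing substituent.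

Step 8
Reactants: 11 3-[(1S)-1-[(tert-butyldimethylsilyl)oxy]-4-methylpent-3-en-1-yl]-5,8-dimethoxynaphthalen-1-ol
Product: 12 2-[(1S)-1-[(tert-butyldimethylsilyl)oxy]-4-methylpent-3-en-1-yl]-5,8-dimethoxynaphthalene-1,4-dione
Conditions: (KSO3)2NO (2.5 equiv), aq. KH2PO4, acetone, rt
Reagents that add atoms: potassium nitrosodisulfonate, [K+].[K+].[O-]S(=O)(=O)N([O])S(=O)(=O)[O-]
Why: Teuber oxidation of a 1-naphthol with a free para position should give the para-quinone, placing the missing oxygen on C1 without touching the dimethoxyarene, the alkene or the silyl ether.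

Step 9
Reactants: 12 2-[(1S)-1-[(tert-butyldimethylsilyl)oxy]-4-methylpent-3-en-1-yl]-5,8-dimethoxynaphthalene-1,4-dione
Product: 13 2-[(1S)-1-hydroxy-4-methylpent-3-en-1-yl]-5,8-dimethoxynaphthalene-1,4-dione
Conditions: HF·pyridine, THF/pyridine, 0 °C to rt
Reagents that add atoms: none
Why: Fluoride-mediated desilylation under buffered, non-basic conditions should spare the base-sensitive quinone and leave the carbinol centre untouched.

Step 10
Reactants: 13 2-[(1S)-1-hydroxy-4-methylpent-3-en-1-yl]-5,8-dimethoxynaphthalene-1,4-dione; 14 3-methylbutanoic acid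
Product: 15 (1S)-1-(5,8-dimethoxy-1,4-dioxo-1,4-dihydronaphthalen-2-yl)-4-methylpent-3-en-1-yl 3-methylbutanoate
Conditions: 14, DCC, DMAP (cat.), CH2Cl2, 0 °C to rt
Reagents that add atoms: none
Why: Steglich esterification acylates the only hydroxyl group at oxygen, so the configuration is retained.

Step 11
Reactants: 15 (1S)-1-(5,8-dimethoxy-1,4-dioxo-1,4-dihydronaphthalen-2-yl)-4-methylpent-3-en-1-yl 3-methylbutanoate
Product: 17 isovalerylalkannin, (1S)-1-(5,8-dihydroxy-1,4-dioxo-1,4-dihydronaphthalen-2-yl)-4-methylpent-3-en-1-yl 3-methylbutanoate, via naphthodiquinone ester 16 (not isolated)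
Conditions: AgO, 6 M HNO3, acetone, rt, 5–10 min; then aq. Na2S2O4, CHCl3/H2O
Reagents that add atoms: water, O
Why: Oxidative demethylation with argentic oxide should convert the deactivated dimethoxy ring A into a second quinone (water attacks the ipso carbons, methanol leaves), and two-electron reduction of the diquinone gives the naphthazarin, whose tautomers are one compound.

Compound list
1 | 4-methylpent-3-enoic acid | CC(C)=CCC(=O)O | starting material
2 | N-methoxy-N,4-dimethylpent-3-enamide | CC(C)=CCC(=O)N(C)OC | intermediate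
3 | ethynyltrimethylsilane | C#C[Si](C)(C)C | starting material
4 | 6-methyl-1-(trimethylsilyl)hept-5-en-1-yn-3-one | CC(C)=CCC(=O)C#C[Si](C)(C)C | intermediate
5 | (3S)-6-methyl-1-(trimethylsilyl)hept-5-en-1-yn-3-ol | CC(C)=CC[C@H](O)C#C[Si](C)(C)C | intermediate
6 | (3S)-3-[(tert-butyldimethylsilyl)oxy]-6-methyl-1-(trimethylsilyl)hept-5-en-1-yne | CC(C)=CC[C@H](O[Si](C)(C)C(C)(C)C)C#C[Si](C)(C)C | intermediate
7 | (3S)-3-[(tert-butyldimethylsilyl)oxy]-6-methylhept-5-en-1-yne | CC(C)=CC[C@H](O[Si](C)(C)C(C)(C)C)C#C | intermediate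
8 | 2,5-dimethoxybenzoyl chloride | COc1ccc(OC)c(c1)C(Cl)=O | starting material
9 | trimethylsulfoxonium iodide | C[S+](C)(C)=O.[I-] | starting material
10 | 1-(2,5-dimethoxyphenyl)-2-[dimethyl(oxo)-λ6-sulfanylidene]ethan-1-one | COc1ccc(OC)c(c1)C(=O)C=S(C)(C)=O | intermediate
11 | 3-[(1S)-1-[(tert-butyldimethylsilyl)oxy]-4-methylpent-3-en-1-yl]-5,8-dimethoxynaphthalen-1-ol | CC(C)=CC[C@H](O[Si](C)(C)C(C)(C)C)c1cc(O)c2c(OC)ccc(OC)c2c1 | intermediate
12 | 2-[(1S)-1-[(tert-butyldimethylsilyl)oxy]-4-methylpent-3-en-1-yl]-5,8-dimethoxynaphthalene-1,4-dione | CC(C)=CC[C@H](O[Si](C)(C)C(C)(C)C)C1=CC(=O)c2c(OC)ccc(OC)c2C1=O | intermediate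
13 | 2-[(1S)-1-hydroxy-4-methylpent-3-en-1-yl]-5,8-dimethoxynaphthalene-1,4-dione | CC(C)=CC[C@H](O)C1=CC(=O)c2c(OC)ccc(OC)c2C1=O | intermediate
14 | 3-methylbutanoic acid | CC(C)CC(=O)O | starting material
15 | (1S)-1-(5,8-dimethoxy-1,4-dioxo-1,4-dihydronaphthalen-2-yl)-4-methylpent-3-en-1-yl 3-methylbutanoate | CC(C)=CC[C@H](OC(=O)CC(C)C)C1=CC(=O)c2c(OC)ccc(OC)c2C1=O | intermediate
16 | (1S)-4-methyl-1-(1,4,5,8-tetraoxo-1,4,5,8-tetrahydronaphthalen-2-yl)pent-3-en-1-yl 3-methylbutanoate | CC(C)=CC[C@H](OC(=O)CC(C)C)C1=CC(=O)C2=C(C1=O)C(=O)C=CC2=O | intermediate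
17 | isovalerylalkannin, (1S)-1-(5,8-dihydroxy-1,4-dioxo-1,4-dihydronaphthalen-2-yl)-4-methylpent-3-en-1-yl 3-methylbutanoate | CC(C)=CC[C@H](OC(=O)CC(C)C)C1=CC(=O)c2c(O)ccc(O)c2C1=O | target

Total step count: 11. Longest linear sequence: 10 steps (steps 1–5, then 7–11).

Steps most likely to fail

Step 7. The terminal alkyne may be consumed at rhodium by acetylide formation or oligomerisation, metalation of the C–H flanked by the acyl and OMe groups may be slow, or insertion may proceed with the reverse regiochemistry. The fallback sets out from 7 and comes back at 11, fixing the regiochemistry by cross-coupling. 2-Bromo-1,4-dimethoxybenzene is lithiated between Br and OMe (LDA, THF, −78 °C) and acetylated with N-methoxy-N-methylacetamide to give 1-(2-bromo-3,6-dimethoxyphenyl)ethan-1-one F1. Sonogashira coupling of F1 with 7 (PdCl2(MeCN)2, XPhos, Cs2CO3, MeCN, 70 °C) should give 1-{2-[(3S)-3-[(tert-butyldimethylsilyl)oxy]-6-methylhept-5-en-1-yn-1-yl]-3,6-dimethoxyphenyl}ethan-1-one F2. Its potassium enolate (KHMDS, THF, −78 °C to rt) should close by 6-endo-dig carbocyclisation onto the alkyne to give 11.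

Step 11. The prenyl double bond may be over-oxidised, the ester-bearing carbon may ionise in nitric acid, or the deactivated ring A may be oxidised incompletely. The fallback sets out from 15 and comes back at 17, transferring the oxidation state between the rings instead. Reductive acetylation (Zn, Ac2O, NaOAc, rt) should give (1S)-1-[1,4-bis(acetyloxy)-5,8-dimethoxynaphthalen-2-yl]-4-methylpent-3-en-1-yl 3-methylbutanoate F3. Its still electron-rich dimethoxy ring is oxidised with (NH4)2Ce(NO3)6 (MeCN/H2O, 0 °C) to (1S)-1-[1,4-bis(acetyloxy)-5,8-dioxo-5,8-dihydronaphthalen-2-yl]-4-methylpent-3-en-1-yl 3-methylbutanoate F4. The two labile aryl acetates are then removed selectively (NH4OAc, aq. MeOH, rt) to give 17 as its tautomer.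

Step 3. The skipped double bond may migrate into conjugation before reduction, or facial discrimination may be insufficient. The fallback sets out from 4 and comes back at 5 by resolution. Luche reduction (NaBH4, CeCl3·7H2O, MeOH, −78 °C) gives racemic 6-methyl-1-(trimethylsilyl)hept-5-en-1-yn-3-ol F5. Esterification with (S)-O-acetylmandelic acid (DCC, DMAP, CH2Cl2) gives two diastereomers that are separated by chromatography: (3S)-6-methyl-1-(trimethylsilyl)hept-5-en-1-yn-3-yl (2S)-2-(acetyloxy)-2-phenylacetate F6 and its (3R) diastereomer, (3R)-6-methyl-1-(trimethylsilyl)hept-5-en-1-yn-3-yl (2S)-2-(acetyloxy)-2-phenylacetate F7, which is set aside. Reductive cleavage of F6 (DIBAL-H, CH2Cl2, −78 °C) returns 5.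

Further compounds
F1 | step 7 | 1-(2-bromo-3,6-dimethoxyphenyl)ethan-1-one | CC(=O)c1c(Br)c(OC)ccc1OC
F2 | step 7 | 1-{2-[(3S)-3-[(tert-butyldimethylsilyl)oxy]-6-methylhept-5-en-1-yn-1-yl]-3,6-dimethoxyphenyl}ethan-1-one | CC(=O)c1c(C#C[C@H](CC=C(C)C)O[Si](C)(C)C(C)(C)C)c(OC)ccc1OC
F3 | step 11 | (1S)-1-[1,4-bis(acetyloxy)-5,8-dimethoxynaphthalen-2-yl]-4-methylpent-3-en-1-yl 3-methylbutanoate | CC(C)=CC[C@H](OC(=O)CC(C)C)c1cc(OC(C)=O)c2c(OC)ccc(OC)c2c1OC(C)=O
F4 | step 11 | (1S)-1-[1,4-bis(acetyloxy)-5,8-dioxo-5,8-dihydronaphthalen-2-yl]-4-methylpent-3-en-1-yl 3-methylbutanoate | CC(C)=CC[C@H](OC(=O)CC(C)C)c1cc(OC(C)=O)c2C(=O)C=CC(=O)c2c1OC(C)=O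
F5 | step 3 | racemic 6-methyl-1-(trimethylsilyl)hept-5-en-1-yn-3-ol | CC(C)=CCC(O)C#C[Si](C)(C)C
F6 | step 3 | (3S)-6-methyl-1-(trimethylsilyl)hept-5-en-1-yn-3-yl (2S)-2-(acetyloxy)-2-phenylacetate | CC(C)=CC[C@H](OC(=O)[C@@H](OC(C)=O)c1ccccc1)C#C[Si](C)(C)C
F7 | step 3 | (3R)-6-methyl-1-(trimethylsilyl)hept-5-en-1-yn-3-yl (2S)-2-(acetyloxy)-2-phenylacetate | CC(C)=CC[C@@H](OC(=O)[C@@H](OC(C)=O)c1ccccc1)C#C[Si](C)(C)C
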